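Both halves carry the same C6/C7 stereodiad and the same 2-(hydroxymethyl)acrylate. Both are therefore drawn from one intermediate and joined last by opening a C4 spiro-epoxide with the butenolide-half acid. Everything rests on a lactone-tethered ring-closing metathesis. It exploits two features of the cyclohexane half. The acrylate CH2OH is cis to ring carbon C6, and the C5 carboxyl is the trans-diequatorial neighbour of C6. C5–C(=O)–O–CH2–Cα=CH–C6 can therefore exist as a seven-membered lactone fused to the cyclohexane. One operation forms the Cα=CH bond, fixes its geometry and masks acid and alcohol. The precursor is the 2-(tert-butoxycarbonyl)allyl ester of the C6-vinyl, C4-spiro-epoxy C5 acid.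

Key step: step 10

Remark on locants: in the cyclohexane half C4 is the carbinol carbon, C5 carries CO2H, C6 the acrylate and C7 the isopropyl group, followed by C8 and C9. Primes mark the butenolide half. β is the ring face that carries the C7 isopropyl group and α is the other face. In the chair the C5, C6 and C7 substituents are all equatorial; at C4, β is axial and α is equatorial.

Assumption: the sense of induction in step 1 follows the accepted enamine-shielding model, under which the (R)-catalyst gives (R)-3; if it ran the other way, the antipodal catalyst would be used.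

Step 1
Reactants: 1 isovaleraldehyde; 2 methyl vinyl ketone
Product: 3 (R)-2-isopropyl-5-oxohexanal
Conditions: (R)-2-[methoxy(diphenyl)methyl]pyrrolidine (5 mol %), ethyl 3,4-dihydroxybenzoate (20 mol %), neat, 4 °C
Reagents that add atoms: none
Why: Enamine-catalysed asymmetric Michael addition: the diphenyl(methoxy)methyl group of the (R)-catalyst shields one face of the (E)-enamine of 1, so that the hydrogen-bond-activated enone should be taken up on the open face and set C7 as (R).

Step 2
Reactants: 3 (R)-2-isopropyl-5-oxohexanal
Product: 4 (R)-4-isopropylcyclohex-2-en-1-one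
Conditions: KOH (0.2 equiv), n-Bu4NOH (cat.), Et2O/THF/H2O, reflux
Reagents that add atoms: none
Why: Intramolecular aldol condensation (6-enolexo closure of the methyl ketone enolate onto the aldehyde, then E1cB loss of water), in which C7 becomes the γ-carbon of the enone and should keep its configuration under the mild two-phase base.

Step 3
Reactants: 4 (R)-4-isopropylcyclohex-2-en-1-one; 5 vinylmagnesium bromide
Product: 6 trimethylsilyl enol ether (C4=C5) of trans-4-isopropyl-3-vinylcyclohexanone
Conditions: CuI·2LiCl (10 mol %), TMSCl, THF, −78 → −40 °C; Et3N, cold aq. NaHCO3 work-up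
Reagents that add atoms: chlorotrimethylsilane, C[Si](C)(C)Cl
Why: Copper-catalysed, silyl-chloride-accelerated conjugate addition of a Grignard reagent: the vinyl copper species should add to C6 anti to the neighbouring C7 isopropyl group, which sets C6 trans to C7, and O-silylation stores the enolate regiospecifically as the C4=C5 enol ether.

Step 4
Reactants: 6 silyl enol ether; 7 formaldehyde (37 % aq.)
Product: 8 all-equatorial C5-hydroxymethyl ketone
Conditions: Yb(OTf)3 (10 mol %), THF/H2O, rt
Reagents that add atoms: none
Why: Lanthanide-triflate-catalysed aqueous Mukaiyama aldol reaction (hydroxymethylation): formaldehyde should be attacked by C5 on the face anti to the C6 vinyl group, and the resulting all-equatorial ketone is also the thermodynamic C5 epimer, so C5 is set trans to C6; a CH2OH group serves as the latent C5 carboxyl because it leaves the ketone non-acidic for step 6.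

Step 5
Reactants: 8 C5-hydroxymethyl ketone
Product: 9 TBS ether of 8
Conditions: TBSCl, imidazole, CH2Cl2, 0 °C → rt
Reagents that add atoms: tert-butyldimethylsilyl chloride, CC(C)(C)[Si](C)(C)Cl
Why: Standard silylation of a primary alcohol, which removes the hydroxyl proton and the retro-aldol pathway before the basic ylide step.

Step 6
Reactants: 9 TBS ether ketone; 10 trimethylsulfonium iodide
Product: 11 C4 spiro-epoxide (O α/equatorial, CH2 β/axial) with C5 CH2OTBS
Conditions: n-BuLi, THF, 0 °C (ylide); then 9, 0 °C → rt
Reagents that add atoms: none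
Why: Corey–Chaykovsky epoxidation: the small, irreversibly adding dimethylsulfonium methylide should attack the chair ketone along the axial trajectory (only C6–H and C8–H are 1,3-diaxial), which places CH2 axial and O equatorial at C4 as the target requires, leaves the vinyl group untouched, and delivers C4 in the form needed for the fragment union, since a free C4–CH2OH beside a C5 acyl group would close a γ-lactone.

Step 7
Reactants: 11 TBS epoxide
Product: 12 epoxy alcohol
Conditions: TBAF, AcOH (1:1), THF, 0 °C → rt
Reagents that add atoms: none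
Why: Fluoride-mediated desilylation, with acetic acid buffering the alkoxide so that neither the epoxide nor C5 is disturbed.

Step 8
Reactants: 12 epoxy alcohol
Product: 13 C6-vinyl C4-spiro-epoxy C5 acid
Conditions: TEMPO (20 mol %), PhI(OAc)2 (2.5 equiv), MeCN/H2O (1:1), rt
Reagents that add atoms: water, O
Why: Oxoammonium (TEMPO)-catalysed oxidation of a primary alcohol through the aldehyde hydrate to the acid, whose weakly acidic medium should spare the vinyl group and the epoxide, while C5 already holds the more stable equatorial configuration.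

Step 9
Reactants: 13 epoxy acid; 14 tert-butyl 2-(bromomethyl)acrylate
Product: 15 2-(tert-butoxycarbonyl)allyl ester of 13
Conditions: Cs2CO3, DMF, 0 °C → rt
Reagents that add atoms: none
Why: O-Alkylation (SN2) of the caesium carboxylate with an activated allylic bromide, which needs no activation of the hindered C5 carboxyl and so cannot epimerise C5; the tert-butyl ester is chosen because it outlasts hydroxide in step 11 and leaves under acid at the end.

Step 10
Reactants: 15 2-(tert-butoxycarbonyl)allyl ester
Product: 16 trans-fused unsaturated ε-lactone tert-butyl ester (C4 spiro-epoxide retained)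
Conditions: Hoveyda–Grubbs II (10 mol %, two portions), toluene (2 mM), 80 °C, Ar sparge
Reagents that add atoms: none
Why: Ring-closing metathesis: the ruthenium alkylidene loads on the C6 vinyl group, the only monosubstituted and electron-neutral alkene, adds [2+2] to the tethered 1,1-disubstituted acrylate alkene and cycloreverts with loss of ethene, which forms the Cα=CH bond. The closest known reaction type is the second-generation-catalyst RCM of methacrylates and of 2-(alkoxycarbonyl)allyl esters and ethers with terminal vinyl groups to cyclic trisubstituted enoates. The ring closed is the seven-membered lactone C5–C(=O)–O–CH2–Cα=CH–C6, closed at the alkene, which is endocyclic and can therefore only hold the CH2O carbon cis to C6, the geometry of both acrylates of 26. No stereocentre is formed, and C4–C7 are spectators that are not epimerised under neutral conditions. The step needs ring closure over oligomerisation: the two arms sit trans-diequatorial on a locked chair, the acrylate alkene does not homodimerise, and high dilution with removal of ethene does the rest. The epoxide and the tert-butyl ester are inert to the catalyst, and the tert-butyl ester later allows the lactone alone to be opened.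

Step 11
Reactants: 16 epoxy ε-lactone
Product: 17 epoxy C5 acid carrying the (E)-2-(hydroxymethyl)acrylate tert-butyl ester at C6 (divided between steps 12 and 13)
Conditions: LiOH (1.2 equiv), THF/H2O, 0 °C; aq. NaH2PO4 to pH 4–5
Reagents that add atoms: lithium hydroxide, [Li+].[OH-]
Why: Saponification: hydroxide should attack the strained, s-cis-locked allylic ε-lactone far faster than the tert-butyl enoate, the alkene geometry is no longer at risk, and β-elimination of the epoxide is disfavoured because its C4–O bond is equatorial and lies close to the nodal plane of a C5 enolate.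

Step 12
Reactants: 17 hydroxy epoxy acid
Product: 18 di-tert-butyl ester epoxide (cyclohexane-half electrophile)
Conditions: O-tert-butyl-N,N′-diisopropylisourea, CH2Cl2, rt
Reagents that add atoms: O-tert-butyl-N,N′-diisopropylisourea, CC(C)NC(=NC(C)C)OC(C)(C)C
Why: Alkylative tert-butyl ester formation with an O-alkylisourea (the C–O bond is made at the alkyl carbon under neutral conditions), which is insensitive to the hindrance at C5, leaves alcohol and epoxide alone, and blocks the only internal acid that could compete in step 16.

Step 13
Reactants: 17 hydroxy epoxy acid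
Product: 20 cis-fused β-hydroxy-γ-lactone tert-butyl ester, via iodohydrin lithium carboxylate 19 (not isolated)
Conditions: LiI (0.3 equiv), THF, 50 °C
Reagents that add atoms: none
Why: Halide-catalysed addition of a carboxylic acid to an epoxide, here intramolecular: iodide opens the lithium-activated epoxide at its CH2 terminus and the cis C5 carboxylate displaces iodide in a 5-exo-tet closure, so C4 is never touched.

Step 14
Reactants: 20 β-hydroxy-γ-lactone
Product: 23 butenolide hydroxy tert-butyl ester, via bis(trifluoroacetate) 21 (not isolated), via butenolide primary trifluoroacetate 22 (not isolated)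
Conditions: (CF3CO)2O, Et3N, CH2Cl2, −20 °C → rt; then MeOH, rt
Reagents that add atoms: none
Why: Acylation followed by E1cB elimination: both hydroxyls are trifluoroacetylated, the ring-fusion trifluoroacetate stands nearly perpendicular to the lactone plane and leaves from the lactone enolate to give the tetrasubstituted butenolide, and the primary trifluoroacetate that served as transient protection is removed by methanolysis.

Step 15
Reactants: 23 butenolide tert-butyl ester
Product: 24 butenolide-half hydroxy acid
Conditions: TFA/CH2Cl2 (1:3), 0 °C → rt; brief aq. NaHCO3, then pH 3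
Reagents that add atoms: none
Why: Acidolysis of a tert-butyl ester (AAL1, loss of 2-methylpropene), which avoids any strong base on the doubly allylic C6′–H and leaves the butenolide and the electron-poor allylic alcohol intact.

Step 16
Reactants: 18 di-tert-butyl ester epoxide; 24 butenolide-half acid (slight excess)
Product: 25 coupled di-tert-butyl ester
Conditions: Cs2CO3 (0.3 equiv), DMF, 70 °C
Reagents that add atoms: none
Why: Base-catalysed ring opening of an epoxide by a carboxylate (SN2 at the unsubstituted carbon): the caesium salt of 24 attacks the axial CH2, C4 keeps its configuration and appears as the equatorial tertiary alcohol, the remaining free acid protonates the alkoxide, and the unactivated hydroxyl groups of both partners need no protection.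

Step 17
Reactants: 25 coupled di-tert-butyl ester
Product: 26 CNP0071646.2
Conditions: TFA/CH2Cl2 (1:3), 0 °C → rt; brief aq. NaHCO3, then pH 3
Reagents that add atoms: none
Why: Acidolysis (AAL1) of both tert-butyl esters, in which the tertiary C4 alcohol should resist ionisation because it is flanked by the acyloxymethyl and carboxyl-bearing carbons, and no ester of 26 meets base beyond a short hydrogen carbonate wash.

Compound list

1 | isovaleraldehyde (3-methylbutanal) | CC(C)CC=O | starting material
2 | methyl vinyl ketone | CC(=O)C=C | starting material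
3 | (R)-2-isopropyl-5-oxohexanal | CC(C)[C@H](C=O)CCC(C)=O | intermediate
4 | (R)-4-isopropylcyclohex-2-en-1-one | CC(C)[C@H]1CCC(=O)C=C1 | intermediate
5 | vinylmagnesium bromide | C=C[Mg]Br | starting material
6 | {[(3R,4R)-4-isopropyl-3-vinylcyclohex-1-en-1-yl]oxy}trimethylsilane (C6 vinyl α, C7 i-Pr β) | CC(C)[C@H]1CCC(O[Si](C)(C)C)=C[C@@H]1C=C | intermediate
7 | formaldehyde | C=O | starting material
8 | 2-(hydroxymethyl)-4-isopropyl-3-vinylcyclohexan-1-one, all-equatorial (C5 CH2OH β, C6 vinyl α, C7 i-Pr β) | CC(C)[C@H]1CCC(=O)[C@@H](CO)[C@@H]1C=C | intermediate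
9 | tert-butyldimethylsilyl ether of 8 | CC(C)[C@H]1CCC(=O)[C@@H](CO[Si](C)(C)C(C)(C)C)[C@@H]1C=C | intermediate
10 | trimethylsulfonium iodide | C[S+](C)C.[I-] | starting material
11 | 1-oxaspiro[2.5]octane: C4–O α (equatorial), C4–CH2 β (axial), C5 CH2OTBS β, C6 vinyl α, C7 i-Pr β | CC(C)[C@H]1CC[C@@]2(CO2)[C@@H](CO[Si](C)(C)C(C)(C)C)[C@@H]1C=C | intermediate
12 | epoxy alcohol (11 with free C5 CH2OH) | CC(C)[C@H]1CC[C@@]2(CO2)[C@@H](CO)[C@@H]1C=C | intermediate
13 | epoxy acid (C5 CO2H β, C6 vinyl α, C7 i-Pr β, C4 spiro-epoxide O α) | CC(C)[C@H]1CC[C@@]2(CO2)[C@@H](C(=O)O)[C@@H]1C=C | intermediate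
14 | tert-butyl 2-(bromomethyl)acrylate | C=C(CBr)C(=O)OC(C)(C)C | starting material
15 | 2-(tert-butoxycarbonyl)allyl ester of 13 | CC(C)[C@H]1CC[C@@]2(CO2)[C@@H](C(=O)OCC(=C)C(=O)OC(C)(C)C)[C@@H]1C=C | intermediate
16 | trans-fused ε-lactone C5–C(=O)–O–CH2–Cα=CH–C6, Cα bearing CO2t-Bu, C4 spiro-epoxide (O α), C7 i-Pr β | CC(C)[C@H]1CC[C@@]3(CO3)[C@H]2C(=O)OCC(C(=O)OC(C)(C)C)=C[C@H]12 | intermediate
17 | epoxy C5 acid with (E)-CH=C(CH2OH)CO2t-Bu at C6 (α) | CC(C)[C@H]1CC[C@@]2(CO2)[C@@H](C(=O)O)[C@@H]1/C=C(\CO)C(=O)OC(C)(C)C | intermediate
18 | C5 tert-butyl ester of 17 | CC(C)[C@H]1CC[C@@]2(CO2)[C@@H](C(=O)OC(C)(C)C)[C@@H]1/C=C(\CO)C(=O)OC(C)(C)C | intermediate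
19 | iodohydrin lithium carboxylate (C4–OH α, C4–CH2I β) | CC(C)[C@H]1CC[C@@](O)(CI)[C@@H](C(=O)[O-])[C@@H]1/C=C(\CO)C(=O)OC(C)(C)C.[Li+] | intermediate
20 | cis-fused β-hydroxy-γ-lactone C5–C(=O)–O–CH2–C4 (C4–OH α, C5–H α) with (E)-CH=C(CH2OH)CO2t-Bu at C6 | CC(C)[C@H]1CC[C@@]2(O)COC(=O)[C@H]2[C@@H]1/C=C(\CO)C(=O)OC(C)(C)C | intermediate
21 | bis(trifluoroacetate) of 20 | CC(C)[C@H]1CC[C@@]2(OC(=O)C(F)(F)F)COC(=O)[C@H]2[C@@H]1/C=C(\COC(=O)C(F)(F)F)C(=O)OC(C)(C)C | intermediate
22 | primary trifluoroacetate of 23 | CC(C)[C@H]1CCC2=C(C(=O)OC2)[C@@H]1/C=C(\COC(=O)C(F)(F)F)C(=O)OC(C)(C)C | intermediate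
23 | tert-butyl (E)-2-(hydroxymethyl)-3-[(4S,5R)-5-isopropyl-3-oxo-1,3,4,5,6,7-hexahydroisobenzofuran-4-yl]acrylate | CC(C)[C@H]1CCC2=C(C(=O)OC2)[C@@H]1/C=C(\CO)C(=O)OC(C)(C)C | intermediate
24 | (E)-2-(hydroxymethyl)-3-[(4S,5R)-5-isopropyl-3-oxo-1,3,4,5,6,7-hexahydroisobenzofuran-4-yl]acrylic acid | CC(C)[C@H]1CCC2=C(C(=O)OC2)[C@@H]1/C=C(\CO)C(=O)O | intermediate
25 | di-tert-butyl ester of 26 (C5 and C6-acrylate carboxyls) | CC(C)[C@H]1CC[C@@](O)(COC(=O)/C(=C/[C@H]2C3=C(CC[C@@H]2C(C)C)COC3=O)CO)[C@@H](C(=O)OC(C)(C)C)[C@@H]1/C=C(\CO)C(=O)OC(C)(C)C | intermediate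
26 | CNP0071646.2 (C4 S, C5 S, C6 S, C7 R; C6′ S, C7′ R; both acrylates E) | CC(C)[C@H]1CC[C@@](O)(COC(=O)/C(=C/[C@H]2C3=C(CC[C@@H]2C(C)C)COC3=O)CO)[C@@H](C(=O)O)[C@@H]1/C=C(\CO)C(=O)O | target

Total step count: 17. Longest linear sequence: 16 (steps 1–11, 13–17).

Steps most likely to fail

Step 10. The ester must leave its preferred s-trans conformation before the alkylidene at C6 can reach the electron-poor 1,1-disubstituted alkene. Oligomerisation through the vinyl groups or catalyst decay may therefore outrun ring closure.
- The fallback replaces metathesis by olefination and cross-coupling. It sets out from 13 and comes back at 17.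
- Mitsunobu esterification (2-(trimethylsilyl)ethanol, PPh3, DIAD) gives the 2-(trimethylsilyl)ethyl ester F1.
- Ozonolysis of the vinyl group (O3, CH2Cl2, −78 °C; PPh3) gives the C6 aldehyde F2, which is already the all-equatorial epimer.
- Wittig olefination with tert-butyl bromo(triphenylphosphoranylidene)acetate should give the (Z)-α-bromo enoate F3, with C6 cis to Br.
- Stille coupling with (tributylstannyl)methanol (Pd(PPh3)4, dioxane, heat) replaces Br by CH2OH with retention and gives the hydroxymethyl enoate F4.
- TBAF then frees the C5 acid, which is 17.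

Step 16. Substitution at the neopentyl-type epoxide carbon may be slow. At the temperature it needs, loss of the doubly allylic C6′–H and migration of the acrylate double bond of 24 may then take over.
- The fallback couples first and builds the butenolide afterwards. It sets out from 20 (with 18) and comes back at 25.
- TFA/CH2Cl2 turns 20 into the hydroxy-lactone acid F5, which has no skipped diene and tolerates a full equivalent of caesium base and higher temperature.
- Opening of 18 with F5 gives the coupled hydroxy-lactone F6.
- (CF3CO)2O/Et3N and then MeOH, as in step 14, should eliminate only the lactone β-trifluoroacetate. The C4 trifluoroacetate of the other half has an equatorial C–O bond and a far less acidic α-H.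
- All remaining trifluoroacetates are methanolysed, which gives 25.

Step 14. Acylation of the hindered ring-fusion hydroxyl may stay incomplete, or the amine may shift the acrylate double bond once the butenolide is in place.
- The fallback uses a neutral thermal syn-elimination. It sets out from 20 and comes back at 24.
- TBSCl/imidazole gives the primary silyl ether F7.
- The Burgess reagent (toluene, 60 °C) uses the cis C4′–O/C5′–H pair in an Ei elimination to give the silylated butenolide F8.
- TFA/CH2Cl2 containing a little water removes the silyl ether and the tert-butyl ester together, which gives 24.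

Further compounds

F1 | step 10 | 2-(trimethylsilyl)ethyl ester of 13 | CC(C)[C@H]1CC[C@@]2(CO2)[C@@H](C(=O)OCC[Si](C)(C)C)[C@@H]1C=C
F2 | step 10 | C6 aldehyde (CHO α) from F1 | CC(C)[C@H]1CC[C@@]2(CO2)[C@@H](C(=O)OCC[Si](C)(C)C)[C@@H]1C=O
F3 | step 10 | (Z)-α-bromo enoate tert-butyl ester at C6 | CC(C)[C@H]1CC[C@@]2(CO2)[C@@H](C(=O)OCC[Si](C)(C)C)[C@@H]1/C=C(\Br)C(=O)OC(C)(C)C
F4 | step 10 | 2-(trimethylsilyl)ethyl ester of 17 | CC(C)[C@H]1CC[C@@]2(CO2)[C@@H](C(=O)OCC[Si](C)(C)C)[C@@H]1/C=C(\CO)C(=O)OC(C)(C)C
F5 | step 16 | hydroxy-lactone acid (20 without tert-butyl) | CC(C)[C@H]1CC[C@@]2(O)COC(=O)[C@H]2[C@@H]1/C=C(\CO)C(=O)O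
F6 | step 16 | coupled di-tert-butyl ester with β-hydroxy-γ-lactone in place of the butenolide | CC(C)[C@H]1CC[C@@](O)(COC(=O)/C(=C/[C@H]2[C@@H]3C(=O)OC[C@]3(O)CC[C@@H]2C(C)C)CO)[C@@H](C(=O)OC(C)(C)C)[C@@H]1/C=C(\CO)C(=O)OC(C)(C)C
F7 | step 14 | primary TBS ether of 20 | CC(C)[C@H]1CC[C@@]2(O)COC(=O)[C@H]2[C@@H]1/C=C(\CO[Si](C)(C)C(C)(C)C)C(=O)OC(C)(C)C
F8 | step 14 | primary TBS ether of 23 | CC(C)[C@H]1CCC2=C(C(=O)OC2)[C@@H]1/C=C(\CO[Si](C)(C)C(C)(C)C)C(=O)OC(C)(C)C
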